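Wednesday's flask, with 0.080 M of solid substrate, turned about 0.00340 /d of its charge into target per day, read as summed percent over summed time, and this is a rough reading: each point is good to 1 percentage point, while the readings reach 1.5%.

| flask | solid substrate | reagent | catalyst | remark | time |
|---|---|---|---|---|---|
| Wednesday's | 0.080 M | 0.90 equiv | 0.2 mol% | run made earlier |  |
| Friday's | 1.7 M | 0.90 equiv | 0.2 mol% | run made earlier |  |
| zeta | 0.15 M | 0.900 equiv | 0.2 mol% |  | 4.0 d |
| theta | 0.30 M | 0.900 equiv | 0.2 mol% |  | 4.0 d |
| beta | 0.60 M | 0.900 equiv | 0.2 mol% |  | 4.0 d |
| gamma | 1.2 M | 0.900 equiv | 0.2 mol% |  | 4.0 d |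
| eta | 2.5 M | 0.900 equiv | 0.2 mol% |  | 4.0 d |

| Wednesday's: time / d | Wednesday's: target / % | Friday's: time / d | Friday's: target / % |
|---|---|---|---|
| 0.625 | 0 | 0.250 | 0.3 |
| 1.04 | 0.7 | 0.625 | 5.5 |
| 1.67 | 0 | 1.25 | 11.5 |
| 2.50 | 1.5 | 2.08 | 20.1 |
| 3.00 | 0.8 | 3.00 | 27.9 |

(readings scatter by 1 percentage point)

- given per volume of solution although it is solid: solid substrate
- steps under discussion: starting material + reagent + catalyst -> target + catalyst; target + catalyst <-> isomer of the product + catalyst; solid substrate <-> starting material
- at the start none of the solid substrate is in solution
- "hardly changes" means that all values lie within two and a half points (for a concentration: within two and a half percent of the largest)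

1. [target] at the end for zeta, theta, beta, gamma, eta, in this order
2. how the row runs (rises, then falls / rises all the way / hardly changes / falls all the way / falls, then rises)

We follow the dilute end of the row in slow motion. In the first instants of zeta nothing is in solution, and the solid substrate has to dissolve before any step can run. In the middle, we take it, the charge is in solution and the catalyst comes back from each turn, so the starting material decays by a pseudo-first-order law whose rate coefficient is proportional to the reagent's concentration times the catalyst's. Both scale with the charge c, so we divide Wednesday's pace by the square of its charge and call the result the dilute pace constant κ, 0.531 /M²/d. Integrated, the yield of target is one minus exp(−κ·c·c·t). At the end this gives 4.66% for zeta, or 0.00699 M, and 17.4% for theta, or 0.0522 M, a reckoning that holds the reagent at its charge. On Friday's charge κ would give a pace of 1.53 /d, faster than the 0.0943 /d read from that run, so we commit to κ for zeta and theta and not for the solid-rich flasks.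

The forecast gives 0.005 M, 0.021 M, 0.085 M, 0.32 M and 1.15 M, a row that rises all the way, on the ground that “percent rate is roughly proportional to charge”; at zeta and theta it stands lower than our reckoning.

The flasks give 0.00822 M, 0.0449 M, 0.149 M, 0.395 M and 0.800 M, a row that rises all the way.

    starting material + reagent + catalyst → target + catalyst, rate k1*[starting material]*[reagent]*[catalyst]/(1 + ([starting material]/sat1)) (2.20 M, k = 0.00720 /M²/s)
    target + catalyst ⇌ isomer of the product + catalyst, rate k2*[catalyst]*[target] forward; the back reaction follows from the equilibrium constant (K = 0.600, k = 0.0310 /M/s)
    solid substrate ⇌ starting material, rate k3*(cs3 - [starting material]) while solid is left; crystals form when [starting material] > cs3 (solubility = 0.290 M, k = 1.80 × 10⁻⁵ /s)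

Carried to zeta at 4.00 d, κ gives 4.66% against 5.48% in the flask, and on theta 17.4% against 15.0%, where the forecast stood at 3.33% and 7.00%. In zeta the dissolution of the solid substrate ran earlier than the step to target, half of its turnover done by 0.193 d and 100% of it by 0.800 d, and the step from starting material and reagent to target ran steadily on, with 50% of its turnover behind it at 2.00 d, while reagent stood at 91% of its charge at 4.00 d.

Readings and results were computed from invented constants; scatter was added.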